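**Retrosynthetic overview**

1. The target is a trans-3,4-dibenzyl butyrolactone (ring B). Its C3 benzyl arene is the benzo ring C of a trans 2-aryl(ring D)-3-hydroxymethyl-2,3-dihydrobenzofuran (furan ring F). Its C4 benzyl guaiacyl ring A is etherified at O4 by an erythro guaiacylglycerol unit (ring E, C7/C8).
2. The strategy rests on ring F (O1–C2–C3–C3a–C7a) with its exocyclic CH2OH on C3: it is the pyranone of a flavanone less one ring carbon, the CH2OH carbon being the former carbonyl carbon C4. The C3–C3a bond is therefore made by shifting C4a from C4 to C3 of an (S)-flavanone.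
3. Disconnections: the ring C–CH2 bond (rhodium-catalysed 1,4-addition of the ring C boronate to an α-methylene lactone); C3–C3a (oxidative ring contraction); C2–ring D (asymmetric conjugate addition to 6-bromo-8-methoxychromone).
4. Lactone half: an Evans alkylation sets lactone C4, an Evans syn aldol of the ring A aryloxyacetyl imide sets C8, a Mitsunobu inversion at C7 gives the erythro pair, and a Mannich methylenation gives the acceptor.
5. Ring order: chromone pyranone, then ring F by contraction; lactone B separately; the halves are joined and all five silyl ethers are removed in the last step.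

Key step: step 6

Remark: the facial sense of the palladium/pyridine–oxazoline catalyst in step 5 is assigned by analogy with additions to cyclic enones (the (S)-ligand leading to the 2R series), so the (R)-ligand is specified for the 2S flavanone; if the assignment proved reversed, the enantiomeric ligand would be used with no other change.

**Route**

Step 1
Reactants: 1 2'-hydroxy-3'-methoxyacetophenone
Product: 2 1-(5-bromo-2-hydroxy-3-methoxyphenyl)ethan-1-one
Conditions: NBS, MeCN, 0 °C to rt
Reagents that add atoms: N-bromosuccinimide, O=C1CCC(=O)N1Br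
Why: Electrophilic aromatic bromination should go para to the free hydroxyl (C5'), the only open position that this strongest donor activates, since both ortho positions carry the acetyl and methoxy groups.

Step 2
Reactants: 2 1-(5-bromo-2-hydroxy-3-methoxyphenyl)ethan-1-one
Product: 4 6-bromo-8-methoxy-4H-chromen-4-one, via enaminone 3 (not isolated)
Conditions: Me2NCH(OMe)2, toluene, 100 °C; then conc. HCl, CH2Cl2, 40 °C
Reagents that add atoms: N,N-dimethylformamide dimethyl acetal, COC(OC)N(C)C
Why: Condensation of the acetyl methyl group with the amide acetal followed by acid-promoted oxa-Michael addition of the phenol and loss of dimethylamine is the standard enaminone chromone annulation of 2'-hydroxyacetophenones.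

Step 3
Reactants: 5 4-bromo-2-methoxyphenol
Product: 6 4-bromo-2-methoxyphenyl pivalate
Conditions: t-BuCOCl, Et3N, DMAP (cat.), CH2Cl2, 0 °C to rt
Reagents that add atoms: pivaloyl chloride, CC(C)(C)C(=O)Cl
Why: DMAP-catalysed O-acylation of the phenol installs the electron-poor, hindered ester that later lowers the migratory aptitude of ring D.

Step 4
Reactants: 6 4-bromo-2-methoxyphenyl pivalate
Product: 7 [3-methoxy-4-(pivaloyloxy)phenyl]boronic acid
Conditions: B2(OH)4, KOAc, chloro(2-dicyclohexylphosphino-2',4',6'-triisopropylbiphenyl)[2-(2'-aminobiphenyl)]palladium (second-generation XPhos precatalyst, cat.), XPhos (cat.), EtOH, 80 °C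
Reagents that add atoms: tetrahydroxydiboron, OB(O)B(O)O
Why: Miyaura-type palladium-catalysed borylation of the aryl bromide with tetrahydroxydiboron should give the boronic acid directly, the hindered aryl pivalate tolerating acetate in ethanol.

Step 5
Reactants: 4 6-bromo-8-methoxy-4H-chromen-4-one; 7 [3-methoxy-4-(pivaloyloxy)phenyl]boronic acid
Product: 8 4-[(2S)-6-bromo-8-methoxy-4-oxo-3,4-dihydro-2H-chromen-2-yl]-2-methoxyphenyl pivalate ((S)-flavanone)
Conditions: Pd(OCOCF3)2 (cat.), (R)-4-tert-butyl-2-(pyridin-2-yl)-4,5-dihydrooxazole (cat.), NH4PF6, H2O, ClCH2CH2Cl, 60 °C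
Reagents that add atoms: none
Why: Asymmetric conjugate addition in which an arylpalladium species of divalent palladium (no zerovalent palladium, so the aryl bromide is left alone) adds across C2=C3 of the chromone and the palladium enolate is protonated; the chiral pyridine–oxazoline ligand shields one face and the (R)-ligand is expected to set C2 as S.

Step 6
Reactants: 8 (S)-flavanone; 9 trimethyl orthoformate
Product: 11 methyl (2S,3S)-5-bromo-7-methoxy-2-[3-methoxy-4-(pivaloyloxy)phenyl]-2,3-dihydro-1-benzofuran-3-carboxylate (trans), via enol ether 10 (not isolated)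
Conditions: PhI(OAc)2, conc. H2SO4, HC(OMe)3 (solvent), rt; aq. NaHCO3 work-up
Reagents that add atoms: water, O (work-up)
Why: In acidic trimethyl orthoformate the ketone passes through its dimethyl ketal into enol ether 10, which the trivalent iodine electrophile attacks at C3 on the face anti to the pseudo-equatorial C2 aryl group, and re-ketalisation at C4 then places the C4–C4a bond antiperiplanar to the equatorial C3–I bond. The benzo carbon C4a, activated by the ortho oxygen O1, shifts from C4 to C3 with loss of iodobenzene, leaving a dimethoxycarbenium ion on the extruded C4 that collapses to the methyl ester; the closest known reaction type is the oxidative 1,2-aryl migration of aryl ketones to arylacetic esters with trivalent iodine or trivalent thallium in trimethyl orthoformate, which is established for flavanones as a ring contraction. Ring F is thus closed not by cyclisation but by contraction of the six-membered pyranone through a bridged, phenonium-type 1,2-shift that forms the C3–C3a bond. The new stereocentre C3 is controlled by the existing C2 centre, because anti iodination followed by migration with inversion at C3 places ester and aryl group trans (2S,3S), which is also the thermodynamic isomer, so that any cis ester can be equilibrated with DBU. The step needs migration of C4a in preference to the 2-to-3 shift of ring D (isoflavone pathway) and to dehydrogenation (flavone); the pivalate makes ring D a poor migrating group and a poor donor to a C2 cation, the ring oxygen favours C4a, and C2 is not a reacting centre so its configuration should be kept.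

Step 7
Reactants: 11 trans methyl ester
Product: 12 4-[(2S,3R)-5-bromo-3-(hydroxymethyl)-7-methoxy-2,3-dihydro-1-benzofuran-2-yl]-2-methoxyphenol
Conditions: LiBH4, THF, MeOH (additive), 0 °C to rt
Reagents that add atoms: none
Why: Borohydride reduction converts the methyl ester into the primary alcohol and cleaves the aryl pivalate reductively, while the aryl bromide and both stereocentres are untouched (the descriptor at C3 changes only through priorities).

Step 8
Reactants: 12 bromo phenol alcohol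
Product: 13 (2S,3R)-5-bromo-7-methoxy-2-[3-methoxy-4-(triisopropylsilyloxy)phenyl]-3-[(triisopropylsilyloxy)methyl]-2,3-dihydro-1-benzofuran
Conditions: i-Pr3SiOTf, 2,6-lutidine, CH2Cl2, 0 °C
Reagents that add atoms: triisopropylsilyl trifluoromethanesulfonate, CC(C)[Si](OS(=O)(=O)C(F)(F)F)(C(C)C)C(C)C
Why: Silylation with the silyl triflate and a hindered pyridine base protects phenol and primary alcohol in one operation as base-tolerant, fluoride-labile triisopropylsilyl ethers.

Step 9
Reactants: 13 bis(triisopropylsilyl) aryl bromide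
Product: 14 2-[(2S,3R)-7-methoxy-2-[3-methoxy-4-(triisopropylsilyloxy)phenyl]-3-[(triisopropylsilyloxy)methyl]-2,3-dihydro-1-benzofuran-5-yl]-4,4,5,5-tetramethyl-1,3,2-dioxaborolane
Conditions: B2pin2, PdCl2(dppf) (cat.), KOAc, 1,4-dioxane, 90 °C
Reagents that add atoms: bis(pinacolato)diboron, CC1(C)OB(OC1(C)C)B1OC(C)(C)C(C)(C)O1
Why: Miyaura borylation of the electron-rich aryl bromide under anhydrous acetate conditions should leave the silyl ethers and the benzylic ether C2–O1 intact.

Step 10
Reactants: 15 4-hydroxy-3-methoxybenzyl alcohol; 16 tert-butyl bromoacetate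
Product: 17 tert-butyl 2-[4-(hydroxymethyl)-2-methoxyphenoxy]acetate
Conditions: K2CO3, acetone, 50 °C
Reagents that add atoms: none
Why: Williamson etherification is selective for the phenol, which alone is deprotonated by carbonate, and it introduces the two carbons that become C8 and C9.

Step 11
Reactants: 17 tert-butyl 2-[4-(hydroxymethyl)-2-methoxyphenoxy]acetate
Product: 18 tert-butyl 2-[4-(bromomethyl)-2-methoxyphenoxy]acetate
Conditions: CBr4, PPh3, CH2Cl2, 0 °C
Reagents that add atoms: tetrabromomethane, BrC(Br)(Br)Br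
Why: The Appel reaction converts the benzylic alcohol into the bromide under neutral conditions that spare the tert-butyl ester.

Step 12
Reactants: 19 4-tert-butoxy-4-oxobutanoic acid; 20 (R)-4-benzyl-1,3-oxazolidin-2-one
Product: 22 tert-butyl 4-[(4R)-4-benzyl-2-oxo-1,3-oxazolidin-3-yl]-4-oxobutanoate, via mixed pivalic anhydride 21 (not isolated)
Conditions: t-BuCOCl, Et3N, THF, −20 °C; then 20, LiCl, rt
Reagents that add atoms: none
Why: N-Acylation of the oxazolidinone through the mixed pivalic anhydride with lithium chloride activation is the standard mild entry to Evans imides.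

Step 13
Reactants: 22 succinate imide; 18 benzylic bromide
Product: 23 tert-butyl (3R)-3-[(4R)-4-benzyl-2-oxo-1,3-oxazolidine-3-carbonyl]-4-[4-(2-tert-butoxy-2-oxoethoxy)-3-methoxyphenyl]butanoate
Conditions: NaN(SiMe3)2, THF, −78 °C; then 18, −78 to −20 °C
Reagents that add atoms: none
Why: Evans asymmetric alkylation: the chelated Z sodium enolate forms at the more acidic imide α-methylene and the benzylic bromide approaches the face opposite the benzyl group of the auxiliary, which with the (R)-auxiliary sets the future lactone C4 as R.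

Step 14
Reactants: 23 alkylated imide
Product: 24 tert-butyl (3R)-4-[4-(2-tert-butoxy-2-oxoethoxy)-3-methoxyphenyl]-3-(hydroxymethyl)butanoate
Conditions: LiBH4, THF, MeOH (1 equiv), 0 °C
Reagents that add atoms: none
Why: Reductive removal of the auxiliary by borohydride is chemoselective for the activated imide carbonyl over the two tert-butyl esters and does not touch the stereocentre.

Step 15
Reactants: 24 hydroxy bis(tert-butyl ester)
Product: 25 2-[2-methoxy-4-[[(3R)-5-oxooxolan-3-yl]methyl]phenoxy]acetic acid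
Conditions: CF3CO2H, CH2Cl2, 0 °C to rt
Reagents that add atoms: none
Why: Acidolysis cleaves both tert-butyl esters, after which the γ-hydroxy acid lactonises spontaneously to ring B while the aryloxyacetic acid is set free for the next acylation.

Step 16
Reactants: 25 lactone acid; 20 (R)-4-benzyl-1,3-oxazolidin-2-one
Product: 27 (4R)-4-benzyl-3-[2-[2-methoxy-4-[[(3R)-5-oxooxolan-3-yl]methyl]phenoxy]acetyl]-1,3-oxazolidin-2-one, via mixed pivalic anhydride 26 (not isolated)
Conditions: t-BuCOCl, Et3N, THF, −20 °C; then 20, LiCl, rt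
Reagents that add atoms: none
Why: The same mixed-anhydride N-acylation is mild enough to leave the lactone closed and gives the aryloxyacetyl imide needed for the aldol reaction.

Step 17
Reactants: 28 vanillin
Product: 29 3-methoxy-4-(triisopropylsilyloxy)benzaldehyde
Conditions: i-Pr3SiCl, imidazole, DMF, rt
Reagents that add atoms: chlorotriisopropylsilane, CC(C)[Si](Cl)(C(C)C)C(C)C
Why: Imidazole-mediated silylation protects the phenol of ring E as an aryl silyl ether stable to the later boron, borohydride and amide base steps.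

Step 18
Reactants: 27 aryloxyacetyl imide; 29 3-methoxy-4-(triisopropylsilyloxy)benzaldehyde
Product: 30 (4R)-4-benzyl-3-[(2R,3S)-3-hydroxy-2-[2-methoxy-4-[[(3R)-5-oxooxolan-3-yl]methyl]phenoxy]-3-[3-methoxy-4-(triisopropylsilyloxy)phenyl]propanoyl]-1,3-oxazolidin-2-one (syn aldol)
Conditions: n-Bu2BOTf, i-Pr2NEt, CH2Cl2, −78 to 0 °C; then 29, −78 to 0 °C; pH 7 buffer, MeOH, H2O2, 0 °C
Reagents that add atoms: none
Why: Evans syn aldol reaction: the Z dibutylboron enolate of the imide (the lactone is not enolised by the boron triflate and amine) reacts through a chair Zimmerman–Traxler transition state on the face dictated by the (R)-auxiliary, which fixes C8 in its final configuration and gives C7 as the threo epimer to be inverted later.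

Step 19
Reactants: 30 syn aldol adduct
Product: 31 (4R)-4-[[4-[[(1S,2S)-1,3-dihydroxy-1-[3-methoxy-4-(triisopropylsilyloxy)phenyl]propan-2-yl]oxy]-3-methoxyphenyl]methyl]oxolan-2-one (threo diol)
Conditions: NaBH4, THF/H2O, 0 °C to rt
Reagents that add atoms: none
Why: Sodium borohydride in wet THF reduces the activated N-acyl oxazolidinone to the primary alcohol C9–OH and releases the auxiliary, whereas the less electrophilic γ-lactone should survive at this temperature.

Step 20
Reactants: 31 threo diol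
Product: 32 (4R)-4-[[4-[[(1S,2S)-3-(tert-butyldimethylsilyloxy)-1-hydroxy-1-[3-methoxy-4-(triisopropylsilyloxy)phenyl]propan-2-yl]oxy]-3-methoxyphenyl]methyl]oxolan-2-one
Conditions: t-BuMe2SiCl, imidazole, CH2Cl2, 0 °C
Reagents that add atoms: tert-butyldimethylsilyl chloride, CC(C)(C)[Si](C)(C)Cl
Why: Silylation with the bulky chlorosilane is selective for the primary hydroxyl over the hindered secondary benzylic one.

Step 21
Reactants: 32 threo mono-silyl ether
Product: 33 (1R,2S)-3-(tert-butyldimethylsilyloxy)-2-[2-methoxy-4-[[(3R)-5-oxooxolan-3-yl]methyl]phenoxy]-1-[3-methoxy-4-(triisopropylsilyloxy)phenyl]propyl 4-nitrobenzoate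
Conditions: 4-O2NC6H4CO2H, PPh3, DIAD, toluene, 0 °C to rt
Reagents that add atoms: 4-nitrobenzoic acid, O=C(O)c1ccc(cc1)[N+](=O)[O-]
Why: Mitsunobu esterification displaces the oxyphosphonium group at C7 by SN2 attack of the carboxylate and so inverts C7 from S to R to give the erythro pair, the non-polar solvent and the electron-withdrawing aryloxy group on C8 disfavouring ionisation.

Step 22
Reactants: 33 erythro 4-nitrobenzoate
Product: 34 (4R)-4-[[4-[[(1R,2S)-3-(tert-butyldimethylsilyloxy)-1-hydroxy-1-[3-methoxy-4-(triisopropylsilyloxy)phenyl]propan-2-yl]oxy]-3-methoxyphenyl]methyl]oxolan-2-one (erythro alcohol)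
Conditions: K2CO3 (cat.), MeOH, 0 °C
Reagents that add atoms: none
Why: Carbonate-catalysed transesterification removes the activated 4-nitrobenzoate at low temperature, where the aryl silyl ether persists and any methanolysis of the five-membered lactone is reversible in favour of ring closure.

Step 23
Reactants: 34 erythro alcohol
Product: 35 (4R)-4-[[4-[[(1R,2S)-1,3-bis(tert-butyldimethylsilyloxy)-1-[3-methoxy-4-(triisopropylsilyloxy)phenyl]propan-2-yl]oxy]-3-methoxyphenyl]methyl]oxolan-2-one
Conditions: t-BuMe2SiOTf, 2,6-lutidine, CH2Cl2, −78 to 0 °C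
Reagents that add atoms: tert-butyldimethylsilyl trifluoromethanesulfonate, CC(C)(C)[Si](C)(C)OS(=O)(=O)C(F)(F)F
Why: The silyl triflate with a hindered pyridine base silylates the hindered secondary benzylic hydroxyl without enolising the lactone.

Step 24
Reactants: 35 fully silylated lactone
Product: 38 (4R)-4-[[4-[[(1R,2S)-1,3-bis(tert-butyldimethylsilyloxy)-1-[3-methoxy-4-(triisopropylsilyloxy)phenyl]propan-2-yl]oxy]-3-methoxyphenyl]methyl]-3-methylideneoxolan-2-one, via Mannich base 36 (not isolated), via ammonium iodide 37 (not isolated)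
Conditions: LiN(i-Pr)2, THF, −78 °C; CH2=NMe2+ I−, −78 °C to rt; then MeI, MeOH/CH2Cl2, rt; then aq. NaHCO3, CH2Cl2, rt
Reagents that add atoms: Eschenmoser's salt (N,N-dimethylmethyleneiminium iodide), C=[N+](C)C.[I-]
Why: Mannich reaction of the lactone lithium enolate with the iminium salt, N-methylation and E1cB elimination of trimethylamine is the standard α-methylenation of butyrolactones, and the weak bicarbonate base avoids migration of the new double bond into the ring so that C4 is kept.

Step 25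
Reactants: 38 α-methylene lactone; 14 aryl pinacol boronate
Product: 40 (3R,4R)-4-[[4-[[(1R,2S)-1,3-bis(tert-butyldimethylsilyloxy)-1-[3-methoxy-4-(triisopropylsilyloxy)phenyl]propan-2-yl]oxy]-3-methoxyphenyl]methyl]-3-[[(2S,3R)-7-methoxy-2-[3-methoxy-4-(triisopropylsilyloxy)phenyl]-3-[(triisopropylsilyloxy)methyl]-2,3-dihydro-1-benzofuran-5-yl]methyl]oxolan-2-one (trans), via cis lactone 39 (not isolated)
Conditions: [RhCl(cod)]2 (cat.), KOH (cat., aq.), 1,4-dioxane/H2O, 50 °C; then DBU, toluene, rt
Reagents that add atoms: none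
Why: Hayashi–Miyaura 1,4-addition: the aryl group is transferred from boron to a hydroxo complex of monovalent rhodium, adds to the exocyclic methylene and the rhodium enolate is protonated by water, and the new centre C3, formed partly as the cis epimer, is equilibrated by DBU to the trans lactone, which the C4 substituent makes the more stable isomer.

Step 26
Reactants: 40 pentasilyl ether
Product: 41 (3R,4R)-4-[[4-[[(1R,2S)-1,3-dihydroxy-1-(4-hydroxy-3-methoxyphenyl)propan-2-yl]oxy]-3-methoxyphenyl]methyl]-3-[[(2S,3R)-2-(4-hydroxy-3-methoxyphenyl)-3-(hydroxymethyl)-7-methoxy-2,3-dihydro-1-benzofuran-5-yl]methyl]oxolan-2-one (target)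
Conditions: Bu4NF, AcOH, THF, 0 °C to rt
Reagents that add atoms: none
Why: Fluoride cleaves the two aryl and three alkyl silyl ethers in one operation, and buffering with acetic acid keeps the lactone, its α-centre and the 4-hydroxybenzylic alcohol away from free phenoxide or alkoxide base.

**Compound list**

1 | 2'-hydroxy-3'-methoxyacetophenone | CC(=O)c1cccc(OC)c1O | starting material
2 | 1-(5-bromo-2-hydroxy-3-methoxyphenyl)ethan-1-one | CC(=O)c1cc(Br)cc(OC)c1O | intermediate
3 | (E)-1-(5-bromo-2-hydroxy-3-methoxyphenyl)-3-(dimethylamino)prop-2-en-1-one | CN(C)/C=C/C(=O)c1cc(Br)cc(OC)c1O | intermediate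
4 | 6-bromo-8-methoxy-4H-chromen-4-one | O=c1ccoc2c(OC)cc(Br)cc12 | intermediate
5 | 4-bromo-2-methoxyphenol | COc1cc(Br)ccc1O | starting material
6 | 4-bromo-2-methoxyphenyl pivalate | COc1cc(Br)ccc1OC(=O)C(C)(C)C | intermediate
7 | [3-methoxy-4-(pivaloyloxy)phenyl]boronic acid | COc1cc(B(O)O)ccc1OC(=O)C(C)(C)C | intermediate
8 | 4-[(2S)-6-bromo-8-methoxy-4-oxo-3,4-dihydro-2H-chromen-2-yl]-2-methoxyphenyl pivalate | O=C1C[C@@H](c2ccc(OC(=O)C(C)(C)C)c(OC)c2)Oc2c(OC)cc(Br)cc12 | intermediate
9 | trimethyl orthoformate | COC(OC)OC | starting material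
10 | 4-[(2S)-6-bromo-4,8-dimethoxy-2H-chromen-2-yl]-2-methoxyphenyl pivalate (enol ether) | COC1=C[C@@H](c2ccc(OC(=O)C(C)(C)C)c(OC)c2)Oc2c(OC)cc(Br)cc12 | intermediate
11 | methyl (2S,3S)-5-bromo-7-methoxy-2-[3-methoxy-4-(pivaloyloxy)phenyl]-2,3-dihydro-1-benzofuran-3-carboxylate (trans) | Brc1cc(OC)c2c(c1)[C@H](C(=O)OC)[C@@H](c1ccc(OC(=O)C(C)(C)C)c(OC)c1)O2 | intermediate
12 | 4-[(2S,3R)-5-bromo-3-(hydroxymethyl)-7-methoxy-2,3-dihydro-1-benzofuran-2-yl]-2-methoxyphenol | Brc1cc(OC)c2c(c1)[C@H](CO)[C@@H](c1ccc(O)c(OC)c1)O2 | intermediate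
13 | (2S,3R)-5-bromo-7-methoxy-2-[3-methoxy-4-(triisopropylsilyloxy)phenyl]-3-[(triisopropylsilyloxy)methyl]-2,3-dihydro-1-benzofuran | Brc1cc(OC)c2c(c1)[C@H](CO[Si](C(C)C)(C(C)C)C(C)C)[C@@H](c1ccc(O[Si](C(C)C)(C(C)C)C(C)C)c(OC)c1)O2 | intermediate
14 | 2-[(2S,3R)-7-methoxy-2-[3-methoxy-4-(triisopropylsilyloxy)phenyl]-3-[(triisopropylsilyloxy)methyl]-2,3-dihydro-1-benzofuran-5-yl]-4,4,5,5-tetramethyl-1,3,2-dioxaborolane | CC1(C)OB(OC1(C)C)c1cc(OC)c2c(c1)[C@H](CO[Si](C(C)C)(C(C)C)C(C)C)[C@@H](c1ccc(O[Si](C(C)C)(C(C)C)C(C)C)c(OC)c1)O2 | intermediate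
15 | 4-hydroxy-3-methoxybenzyl alcohol | COc1cc(CO)ccc1O | starting material
16 | tert-butyl bromoacetate | CC(C)(C)OC(=O)CBr | starting material
17 | tert-butyl 2-[4-(hydroxymethyl)-2-methoxyphenoxy]acetate | COc1cc(CO)ccc1OCC(=O)OC(C)(C)C | intermediate
18 | tert-butyl 2-[4-(bromomethyl)-2-methoxyphenoxy]acetate | COc1cc(CBr)ccc1OCC(=O)OC(C)(C)C | intermediate
19 | 4-tert-butoxy-4-oxobutanoic acid | CC(C)(C)OC(=O)CCC(=O)O | starting material
20 | (R)-4-benzyl-1,3-oxazolidin-2-one | O=C1N[C@H](Cc2ccccc2)CO1 | starting material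
21 | 4-tert-butoxy-4-oxobutanoic pivalic anhydride | CC(C)(C)OC(=O)CCC(=O)OC(=O)C(C)(C)C | intermediate
22 | tert-butyl 4-[(4R)-4-benzyl-2-oxo-1,3-oxazolidin-3-yl]-4-oxobutanoate | CC(C)(C)OC(=O)CCC(=O)N1[C@H](Cc2ccccc2)COC1=O | intermediate
23 | tert-butyl (3R)-3-[(4R)-4-benzyl-2-oxo-1,3-oxazolidine-3-carbonyl]-4-[4-(2-tert-butoxy-2-oxoethoxy)-3-methoxyphenyl]butanoate | CC(C)(C)OC(=O)C[C@@H](Cc1ccc(OCC(=O)OC(C)(C)C)c(OC)c1)C(=O)N1[C@H](Cc2ccccc2)COC1=O | intermediate
24 | tert-butyl (3R)-4-[4-(2-tert-butoxy-2-oxoethoxy)-3-methoxyphenyl]-3-(hydroxymethyl)butanoate | CC(C)(C)OC(=O)C[C@@H](Cc1ccc(OCC(=O)OC(C)(C)C)c(OC)c1)CO | intermediate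
25 | 2-[2-methoxy-4-[[(3R)-5-oxooxolan-3-yl]methyl]phenoxy]acetic acid | COc1cc(C[C@H]2COC(=O)C2)ccc1OCC(=O)O | intermediate
26 | 2-[2-methoxy-4-[[(3R)-5-oxooxolan-3-yl]methyl]phenoxy]acetic pivalic anhydride | COc1cc(C[C@H]2COC(=O)C2)ccc1OCC(=O)OC(=O)C(C)(C)C | intermediate
27 | (4R)-4-benzyl-3-[2-[2-methoxy-4-[[(3R)-5-oxooxolan-3-yl]methyl]phenoxy]acetyl]-1,3-oxazolidin-2-one | COc1cc(C[C@H]2COC(=O)C2)ccc1OCC(=O)N1[C@H](Cc2ccccc2)COC1=O | intermediate
28 | vanillin | COc1cc(C=O)ccc1O | starting material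
29 | 3-methoxy-4-(triisopropylsilyloxy)benzaldehyde | COc1cc(C=O)ccc1O[Si](C(C)C)(C(C)C)C(C)C | intermediate
30 | (4R)-4-benzyl-3-[(2R,3S)-3-hydroxy-2-[2-methoxy-4-[[(3R)-5-oxooxolan-3-yl]methyl]phenoxy]-3-[3-methoxy-4-(triisopropylsilyloxy)phenyl]propanoyl]-1,3-oxazolidin-2-one | COc1cc([C@H](O)[C@H](C(=O)N2[C@H](Cc3ccccc3)COC2=O)Oc2ccc(C[C@H]3COC(=O)C3)cc2OC)ccc1O[Si](C(C)C)(C(C)C)C(C)C | intermediate
31 | (4R)-4-[[4-[[(1S,2S)-1,3-dihydroxy-1-[3-methoxy-4-(triisopropylsilyloxy)phenyl]propan-2-yl]oxy]-3-methoxyphenyl]methyl]oxolan-2-one (threo) | COc1cc([C@H](O)[C@H](CO)Oc2ccc(C[C@H]3COC(=O)C3)cc2OC)ccc1O[Si](C(C)C)(C(C)C)C(C)C | intermediate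
32 | (4R)-4-[[4-[[(1S,2S)-3-(tert-butyldimethylsilyloxy)-1-hydroxy-1-[3-methoxy-4-(triisopropylsilyloxy)phenyl]propan-2-yl]oxy]-3-methoxyphenyl]methyl]oxolan-2-one | COc1cc([C@H](O)[C@H](CO[Si](C)(C)C(C)(C)C)Oc2ccc(C[C@H]3COC(=O)C3)cc2OC)ccc1O[Si](C(C)C)(C(C)C)C(C)C | intermediate
33 | (1R,2S)-3-(tert-butyldimethylsilyloxy)-2-[2-methoxy-4-[[(3R)-5-oxooxolan-3-yl]methyl]phenoxy]-1-[3-methoxy-4-(triisopropylsilyloxy)phenyl]propyl 4-nitrobenzoate | COc1cc([C@@H](OC(=O)c2ccc(cc2)[N+](=O)[O-])[C@H](CO[Si](C)(C)C(C)(C)C)Oc2ccc(C[C@H]3COC(=O)C3)cc2OC)ccc1O[Si](C(C)C)(C(C)C)C(C)C | intermediate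
34 | (4R)-4-[[4-[[(1R,2S)-3-(tert-butyldimethylsilyloxy)-1-hydroxy-1-[3-methoxy-4-(triisopropylsilyloxy)phenyl]propan-2-yl]oxy]-3-methoxyphenyl]methyl]oxolan-2-one (erythro) | COc1cc([C@@H](O)[C@H](CO[Si](C)(C)C(C)(C)C)Oc2ccc(C[C@H]3COC(=O)C3)cc2OC)ccc1O[Si](C(C)C)(C(C)C)C(C)C | intermediate
35 | (4R)-4-[[4-[[(1R,2S)-1,3-bis(tert-butyldimethylsilyloxy)-1-[3-methoxy-4-(triisopropylsilyloxy)phenyl]propan-2-yl]oxy]-3-methoxyphenyl]methyl]oxolan-2-one | COc1cc([C@@H](O[Si](C)(C)C(C)(C)C)[C@H](CO[Si](C)(C)C(C)(C)C)Oc2ccc(C[C@H]3COC(=O)C3)cc2OC)ccc1O[Si](C(C)C)(C(C)C)C(C)C | intermediate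
36 | (3S,4R)-3-[(dimethylamino)methyl] derivative of 35 (trans Mannich base) | COc1cc([C@@H](O[Si](C)(C)C(C)(C)C)[C@H](CO[Si](C)(C)C(C)(C)C)Oc2ccc(C[C@H]3COC(=O)[C@@H]3CN(C)C)cc2OC)ccc1O[Si](C(C)C)(C(C)C)C(C)C | intermediate
37 | N-methyl quaternary ammonium iodide of 36 | COc1cc([C@@H](O[Si](C)(C)C(C)(C)C)[C@H](CO[Si](C)(C)C(C)(C)C)Oc2ccc(C[C@H]3COC(=O)[C@@H]3C[N+](C)(C)C)cc2OC)ccc1O[Si](C(C)C)(C(C)C)C(C)C.[I-] | intermediate
38 | (4R)-4-[[4-[[(1R,2S)-1,3-bis(tert-butyldimethylsilyloxy)-1-[3-methoxy-4-(triisopropylsilyloxy)phenyl]propan-2-yl]oxy]-3-methoxyphenyl]methyl]-3-methylideneoxolan-2-one | COc1cc([C@@H](O[Si](C)(C)C(C)(C)C)[C@H](CO[Si](C)(C)C(C)(C)C)Oc2ccc(C[C@H]3COC(=O)C3=C)cc2OC)ccc1O[Si](C(C)C)(C(C)C)C(C)C | intermediate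
39 | (3S,4R) cis epimer of 40 at lactone C3 | COc1cc([C@@H](O[Si](C)(C)C(C)(C)C)[C@H](CO[Si](C)(C)C(C)(C)C)Oc2ccc(C[C@H]3COC(=O)[C@H]3Cc3cc(OC)c4c(c3)[C@H](CO[Si](C(C)C)(C(C)C)C(C)C)[C@@H](c3ccc(O[Si](C(C)C)(C(C)C)C(C)C)c(OC)c3)O4)cc2OC)ccc1O[Si](C(C)C)(C(C)C)C(C)C | intermediate
40 | (3R,4R) pentasilyl ether of the target (three triisopropylsilyl and two tert-butyldimethylsilyl groups; trans lactone) | COc1cc([C@@H](O[Si](C)(C)C(C)(C)C)[C@H](CO[Si](C)(C)C(C)(C)C)Oc2ccc(C[C@H]3COC(=O)[C@@H]3Cc3cc(OC)c4c(c3)[C@H](CO[Si](C(C)C)(C(C)C)C(C)C)[C@@H](c3ccc(O[Si](C(C)C)(C(C)C)C(C)C)c(OC)c3)O4)cc2OC)ccc1O[Si](C(C)C)(C(C)C)C(C)C | intermediate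
41 | (3R,4R)-4-[[4-[[(1R,2S)-1,3-dihydroxy-1-(4-hydroxy-3-methoxyphenyl)propan-2-yl]oxy]-3-methoxyphenyl]methyl]-3-[[(2S,3R)-2-(4-hydroxy-3-methoxyphenyl)-3-(hydroxymethyl)-7-methoxy-2,3-dihydro-1-benzofuran-5-yl]methyl]oxolan-2-one | COc1cc([C@@H](O)[C@H](CO)Oc2ccc(C[C@H]3COC(=O)[C@@H]3Cc3cc(OC)c4c(c3)[C@H](CO)[C@@H](c3ccc(O)c(OC)c3)O4)cc2OC)ccc1O | target

**Step count and risks**

Total step count: 26. Longest linear sequence: 15 steps (steps 10, 11, 13 to 16 and 18 to 26, from 4-hydroxy-3-methoxybenzyl alcohol).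

Steps most likely to fail:

Step 6. The aryl shift may take the wrong course: ring D may migrate from C2 to C3 (isoflavone pathway), the ring may be dehydrogenated to the flavone, the bromine-deactivated benzo carbon may migrate slowly, or C2 may partly lose its configuration through acid-induced opening of the pyranone. The fallback is a Wolff ring contraction, which makes the same C3–C3a bond through a ketocarbene instead of a trivalent iodine leaving group. It sets out from 8: condensation with N,N-dimethylformamide dimethyl acetal (toluene, 80 °C) should give 4-[(2R)-6-bromo-3-(dimethylaminomethylidene)-8-methoxy-4-oxo-3,4-dihydro-2H-chromen-2-yl]-2-methoxyphenyl pivalate F1 (same spatial arrangement at C2 as in 8). Diazo transfer with tosyl azide (MeCN, rt) should give the 3-diazoflavanone F2. Irradiation at 365 nm in methanol should expel nitrogen with migration of C4a to C3 to give the ketene F3, which methanol traps as the methyl ester; the portion formed as the cis ester F4 is equilibrated with DBU in CH2Cl2. The sequence comes back to the route at 11.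

Step 21. The electron-rich benzylic oxyphosphonium intermediate may ionise, so that inversion is incomplete, or may eliminate towards the enol ether. The fallback replaces substitution by a redox inversion and sets out from 32: Dess–Martin periodinane (NaHCO3, CH2Cl2, 0 °C) should oxidise the C7 hydroxyl to the aryl ketone F5 without disturbing C8. Reduction with Zn(BH4)2 (Et2O, −20 °C) under chelation control, zinc bridging the carbonyl oxygen and the aryloxy and ortho-methoxy oxygens on C8 and hydride arriving from the side of the C8 hydrogen, should give the erythro alcohol. The sequence comes back to the route at 34.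

Step 25. The electron-rich boronate may undergo protodeboronation, the exocyclic double bond may migrate into the lactone ring under rhodium hydride or base (which would erase C4), or Heck-type β-hydride elimination may compete with protonation. The fallback is the classical enolate benzylation of a saturated lactone and sets out from 13: bromine–lithium exchange with n-BuLi (THF, −78 °C) and quenching with DMF should give the aldehyde F6. NaBH4 (MeOH, 0 °C) gives the benzylic alcohol F7, and CBr4 with PPh3 gives the benzylic bromide F8. The lithium enolate of the saturated lactone 35 (LiN(SiMe3)2, THF, −78 °C) is then alkylated by F8 on the face anti to the C4 substituent, which should give the trans lactone directly. The sequence comes back to the route at 40.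

Further compounds
F1 | step 6 | 4-[(2R)-6-bromo-3-(dimethylaminomethylidene)-8-methoxy-4-oxo-3,4-dihydro-2H-chromen-2-yl]-2-methoxyphenyl pivalate | O=C1C(=CN(C)C)[C@@H](c2ccc(OC(=O)C(C)(C)C)c(OC)c2)Oc2c(OC)cc(Br)cc12
F2 | step 6 | 4-[(2R)-6-bromo-3-diazo-8-methoxy-4-oxo-3,4-dihydro-2H-chromen-2-yl]-2-methoxyphenyl pivalate | O=C1C(=[N+]=[N-])[C@@H](c2ccc(OC(=O)C(C)(C)C)c(OC)c2)Oc2c(OC)cc(Br)cc12
F3 | step 6 | 4-[(2R)-5-bromo-7-methoxy-3-(oxomethylidene)-2,3-dihydro-1-benzofuran-2-yl]-2-methoxyphenyl pivalate (ketene) | Brc1cc(OC)c2c(c1)C(=C=O)[C@@H](c1ccc(OC(=O)C(C)(C)C)c(OC)c1)O2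
F4 | step 6 | methyl (2S,3R)-5-bromo-7-methoxy-2-[3-methoxy-4-(pivaloyloxy)phenyl]-2,3-dihydro-1-benzofuran-3-carboxylate (cis) | Brc1cc(OC)c2c(c1)[C@@H](C(=O)OC)[C@@H](c1ccc(OC(=O)C(C)(C)C)c(OC)c1)O2
F5 | step 21 | (4R)-4-[[4-[[(2S)-3-(tert-butyldimethylsilyloxy)-1-[3-methoxy-4-(triisopropylsilyloxy)phenyl]-1-oxopropan-2-yl]oxy]-3-methoxyphenyl]methyl]oxolan-2-one | COc1cc(C(=O)[C@H](CO[Si](C)(C)C(C)(C)C)Oc2ccc(C[C@H]3COC(=O)C3)cc2OC)ccc1O[Si](C(C)C)(C(C)C)C(C)C
F6 | step 25 | (2S,3R)-7-methoxy-2-[3-methoxy-4-(triisopropylsilyloxy)phenyl]-3-[(triisopropylsilyloxy)methyl]-2,3-dihydro-1-benzofuran-5-carbaldehyde | O=Cc1cc(OC)c2c(c1)[C@H](CO[Si](C(C)C)(C(C)C)C(C)C)[C@@H](c1ccc(O[Si](C(C)C)(C(C)C)C(C)C)c(OC)c1)O2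
F7 | step 25 | [(2S,3R)-7-methoxy-2-[3-methoxy-4-(triisopropylsilyloxy)phenyl]-3-[(triisopropylsilyloxy)methyl]-2,3-dihydro-1-benzofuran-5-yl]methanol | OCc1cc(OC)c2c(c1)[C@H](CO[Si](C(C)C)(C(C)C)C(C)C)[C@@H](c1ccc(O[Si](C(C)C)(C(C)C)C(C)C)c(OC)c1)O2
F8 | step 25 | (2S,3R)-5-(bromomethyl)-7-methoxy-2-[3-methoxy-4-(triisopropylsilyloxy)phenyl]-3-[(triisopropylsilyloxy)methyl]-2,3-dihydro-1-benzofuran | BrCc1cc(OC)c2c(c1)[C@H](CO[Si](C(C)C)(C(C)C)C(C)C)[C@@H](c1ccc(O[Si](C(C)C)(C(C)C)C(C)C)c(OC)c1)O2
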